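**Retrosynthetic overview** (briarellin numbering: ring A = cyclohexenone C1/C10–C14; ring B = tetrahydrofuran C9–O–C2–C1–C10; ring C = nine-membered ether ring C2–C9; ring D = oxepane C3–O–C16–C15–C14–C1–C2)
1. Target 32 ⇐ butyrylation of the C4 hydroxyl of oxepane alcohol 30.
2. 30 ⇐ epoxy alcohol 29: ring D is closed last by 7-exo opening of a 3,4-epoxide at the fully substituted C3 by the C16 hydroxyl, copying the presumed cladiellin → briarellin ether bridging. The enabling feature is the pair of anti-disposed vicinal oxygens on C3 (quaternary, in rings C and D) and C4 (butyrate carbon, ring C), which is the retron of a (3Z)-olefin epoxide, with O16 on the C14 arm of ring A seven atoms from C3.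
3. Ring C ⇐ ring-closing metathesis at C6=C7, after reagent-controlled epoxidation of the (3Z)-olefin; ring B ⇐ γ-lactone by half-reduction and C9 methallylation.
4. Ring A plus the lactone ⇐ endo, anti Diels–Alder union of butenolide 11 (C1–C6, C9, C10) with siloxy diene 20 (C11–C16 and the C15 methyl), two fragments of similar size; C1, C10 and C14 follow from C2.
5. 11 ⇐ propargyl alcohol (carbomagnesiation/allylation, Midland reduction, Lindlar lactonisation); 20 ⇐ (R)-β-methyl-γ-butyrolactone. Ring order: A (with lactone) → B → C → D.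

Key step: step 17

Remark: (4R)-4-methyldihydrofuran-2(3H)-one (12) and the D-fructose-derived Shi ketone are taken as purchasable; the sense of step 5 assumes that the branched alkenyl group of 8 acts as the large group, as n-pentyl does in the Midland reduction of 1-octyn-3-one.

**Step 1**
Reactants: 1 prop-2-yn-1-ol; 2 methylmagnesium bromide; 3 allyl bromide
Product: 4 (2Z)-2-methylhexa-2,5-dien-1-ol
Conditions: MeMgBr (2.3 equiv), CuI (10 mol %), THF, −10 °C → rt; then allyl bromide, 0 °C → rt; H2O work-up
Reagents that add atoms: methylmagnesium bromide (2), C[Mg]Br; allyl bromide (3), C=CCBr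
Why: Copper-catalysed anti-carbomagnesiation of the magnesium propargyl alkoxide puts CH3 on the internal carbon and a chelated vinylmagnesium on the terminal carbon cis to CH2O, and its copper-mediated allylation with retention should give the (Z)-trisubstituted olefin that becomes C3=C4.

**Step 2**
Reactants: 4 (2Z)-2-methylhexa-2,5-dien-1-ol
Product: 5 (2Z)-2-methylhexa-2,5-dienal
Conditions: activated MnO2 (15 equiv), CH2Cl2, rt
Reagents that add atoms: none
Why: Allylic alcohol oxidation on MnO2 is neutral and heterogeneous, so the (Z) geometry and the skipped diene should survive.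

**Step 3**
Reactants: 5 (2Z)-2-methylhexa-2,5-dienal; 6 methyl propiolate
Product: 7 methyl (5Z)-4-hydroxy-5-methylnona-5,8-dien-2-ynoate (racemic)
Conditions: 6, LiN(SiMe3)2, THF, −78 °C; then 5; AcOH quench at −78 °C
Reagents that add atoms: methyl propiolate (6), C#CC(=O)OC
Why: 1,2-Addition of lithium methyl propiolate to the enal (acetylide addition); the carbinol centre is formed racemic and is erased in step 4.

**Step 4**
Reactants: 7 methyl (5Z)-4-hydroxy-5-methylnona-5,8-dien-2-ynoate
Product: 8 methyl (5Z)-5-methyl-4-oxonona-5,8-dien-2-ynoate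
Conditions: activated MnO2 (15 equiv), CH2Cl2, 0 °C; used at once
Reagents that add atoms: none
Why: The alcohol is both allylic and propargylic, so mild MnO2 oxidation should give the ynone without isomerising the (Z)-enone.

**Step 5**
Reactants: 8 methyl (5Z)-5-methyl-4-oxonona-5,8-dien-2-ynoate
Product: 9 methyl (4R,5Z)-4-hydroxy-5-methylnona-5,8-dien-2-ynoate
Conditions: (R)-Alpine-Borane (B-isopinocampheyl-9-BBN from (+)-α-pinene, 2 equiv), concentrated THF, 0 °C → rt; then ethanolamine, Et2O
Reagents that add atoms: none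
Why: Midland reduction of a 4-oxo-2-ynoate: hydride is transferred through a boat-like six-membered transition state with the slim alkynyl group on the hindered side, in the sense that gives (R)-1-octyn-3-ol from 1-octyn-3-one, which sets C2 (4R in 9).

**Step 6**
Reactants: 9 methyl (4R,5Z)-4-hydroxy-5-methylnona-5,8-dien-2-ynoate
Product: 11 (5S)-5-[(2Z)-hexa-2,5-dien-2-yl]furan-2(5H)-one, via hydroxy enoate 10 (not isolated)
Conditions: H2 (1 atm, stopped after 1 equiv), Pd/CaCO3 poisoned with Pb(OAc)2 (Lindlar catalyst), quinoline, EtOAc, rt; then PPTS (cat.), CH2Cl2, rt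
Reagents that add atoms: none
Why: Lindlar syn-semihydrogenation of the alkyne, which binds the poisoned catalyst far more strongly than the olefins, gives the (Z)-γ-hydroxy enoate, and this lactonises to the butenolide without touching the carbinol centre (now 5S).

**Step 7**
Reactants: 12 (4R)-4-methyldihydrofuran-2(3H)-one; 13 1-propynyllithium
Product: 14 (6R)-7-hydroxy-6-methylhept-2-yn-4-one
Conditions: LiC≡CCH3 (1.05 equiv), THF, −78 °C; AcOH quench at −78 °C
Reagents that add atoms: 1-propynyllithium (13), [Li]C#CC
Why: Mono-addition of a lithium acetylide to a lactone: the tetrahedral lithium hemiketal persists at −78 °C and collapses to the hydroxy ynone only on work-up, and C15 is not involved.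

**Step 8**
Reactants: 14 (6R)-7-hydroxy-6-methylhept-2-yn-4-one; 15 tert-butyl(chloro)diphenylsilane
Product: 16 (6R)-7-[tert-butyl(diphenyl)silyl]oxy-6-methylhept-2-yn-4-one
Conditions: TBDPSCl, imidazole, CH2Cl2, 0 °C → rt
Reagents that add atoms: tert-butyl(chloro)diphenylsilane (15), CC(C)(C)[Si](Cl)(c1ccccc1)c1ccccc1
Why: Silylation of the primary hydroxyl traps the open-chain tautomer with a group that withstands the acid, hydride and oxidant steps ahead.

**Step 9**
Reactants: 16 (6R)-7-[tert-butyl(diphenyl)silyl]oxy-6-methylhept-2-yn-4-one; 17 methanol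
Product: 18 (2E,6R)-7-[tert-butyl(diphenyl)silyl]oxy-2-methoxy-6-methylhept-2-en-4-one
Conditions: MeOH (5 equiv), PBu3 (10 mol %), CH2Cl2, rt
Reagents that add atoms: methanol (17), CO
Why: Phosphine-catalysed conjugate addition of methanol to the ynone should give the (E)-vinylogous ester regiospecifically, with the methoxy group on the methyl-bearing carbon (C11).

**Step 10**
Reactants: 18 (2E,6R)-7-[tert-butyl(diphenyl)silyl]oxy-2-methoxy-6-methylhept-2-en-4-one; 19 tert-butyl(chloro)dimethylsilane
Product: 20 tert-butyl{[(2R,3Z,5E)-4-[tert-butyl(dimethyl)silyl]oxy-6-methoxy-2-methylhepta-3,5-dien-1-yl]oxy}diphenylsilane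
Conditions: LiN(i-Pr)2, THF/DMPU (4:1), −78 °C; TBSCl, −78 → 0 °C
Reagents that add atoms: tert-butyl(chloro)dimethylsilane (19), CC(C)(C)[Si](C)(C)Cl
Why: Kinetic α′-deprotonation of the vinylogous ester and O-silylation in the presence of DMPU should give the (Z)-silyl dienol ether (a Danishefsky-type diene) with the C15 arm on the outside of the diene; any (E)-isomer cannot reach the s-cis form and returns as 18 after step 11.

**Step 11**
Reactants: 11 (5S)-5-[(2Z)-hexa-2,5-dien-2-yl]furan-2(5H)-one; 20 siloxy diene
Product: 21 endo Diels–Alder adduct (cis-fused γ-lactone/cyclohexene silyl enol ether)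
Conditions: toluene (1 M), BHT (cat.), 110 °C, sealed tube
Reagents that add atoms: none
Why: Normal-demand Diels–Alder reaction joining two fragments of similar size: the doubly donor-activated C14 terminus bonds to the butenolide β-carbon C1, the diene adds anti to the C2 substituent, and the endo transition state (lactone under the diene) places the outside C15 arm cis to C2, which sets C1, C10 and C14 (C11 is transient).

**Step 12**
Reactants: 21 endo Diels–Alder adduct; 17 methanol
Product: 23 C9 methyl acetal of the bicyclic C11=C12–C13=O enone, via lactol 22 (not isolated)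
Conditions: i-Bu2AlH (1.1 equiv), CH2Cl2, −78 °C; potassium sodium tartrate (KNaC4H4O6) work-up; crude in MeOH, CSA (10 mol %), 0 °C → rt
Reagents that add atoms: methanol (17), CO
Why: The lactone is half-reduced while the ketone is still masked as its silyl enol ether, and acid methanolysis then converts the lactol into the methyl acetal (Fischer glycosidation), cleaves the enol ether and eliminates methanol to give the enone, under acid mild enough to leave the α-centre C14 alone.

**Step 13**
Reactants: 23 C9 methyl acetal enone; 24 trimethyl(2-methylallyl)silane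
Product: 25 2,5-cis-tetrahydrofuran enone with a C9 methallyl group
Conditions: methallyl-TMS (3 equiv), TMSOTf (20 mol %), CH2Cl2, −78 °C
Reagents that add atoms: trimethyl(2-methylallyl)silane (24), C=C(C)C[Si](C)(C)C
Why: Hosomi–Sakurai allylation of the C9 oxocarbenium ion on the convex face of the cis-fused bicycle, anti to the C10–C11 bond, should set C9 with the 2,5-cis relationship to C2, while the β,β-disubstituted enone is inert to the allylsilane at −78 °C.

**Step 14**
Reactants: 25 2,5-cis-tetrahydrofuran enone; 26 potassium peroxymonosulfate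
Product: 27 (3R,4R)-3,4-epoxide of 25
Conditions: D-fructose-derived Shi ketone (30 mol %), Oxone (2KHSO5·KHSO4·K2SO4), K2CO3, Bu4NHSO4, MeCN/dimethoxymethane, aq. Na2B4O7/Na2EDTA buffer (pH 10.5), −5 °C, short reaction time
Reagents that add atoms: potassium peroxymonosulfate (26), [K+].[O-]S(=O)(=O)OO
Why: Shi epoxidation: the chiral dioxirane reacts with the only electron-rich trisubstituted olefin (the vinyl, 1,1-disubstituted and enone olefins are much slower), and the spiro transition state, governed by the position of the C4 hydrogen as in 1-phenylcyclohexene → (R,R)-oxide, should deliver oxygen to the face that gives the (3R,4R)-epoxide.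

**Step 15**
Reactants: 27 (3R,4R)-epoxide
Product: 28 tricyclic (6Z)-olefin with 3,4-epoxide and C16 silyl ether
Conditions: second-generation Grubbs catalyst (H2IMes)(PCy3)Cl2Ru=CHPh (10 mol %), CH2Cl2 (1 mM), 40 °C
Reagents that add atoms: none
Why: Ring-closing metathesis between the C6 vinyl group and the 1,1-disubstituted methallyl olefin, a closure with precedent on 2,5-cis-tetrahydrofuran substrates of the cladiellin family, forms ring C with loss of ethene; the cis-tetrahydrofuran and the cis-epoxide turn both chains to the same side and the ring size enforces the (Z)-olefin.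

**Step 16**
Reactants: 28 tricyclic epoxide silyl ether
Product: 29 tricyclic epoxy alcohol (free C16 hydroxyl)
Conditions: Bu4NF/AcOH (1:1, 3 equiv), THF, 0 °C → rt
Reagents that add atoms: none
Why: Fluoride desilylation, buffered with acetic acid so that neither C14 (α to the ketone) epimerises nor the epoxide opens.

**Step 17**
Reactants: 29 tricyclic epoxy alcohol
Product: 30 oxepane alcohol (4-debutyryl target)
Conditions: (+)-camphor-10-sulfonic acid (10 mol %), 4 Å molecular sieves, CH2Cl2, −20 → 0 °C
Reagents that add atoms: none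
Why: Brønsted-acid activation of the trisubstituted 3,4-epoxide lets O16 attack the fully substituted C3 from the rear of the breaking C3–O bond (borderline SN2 with tertiary cationic character), which forms the C3–O16 bond with inversion and releases the C4 hydroxyl; the closest known reaction type is the acid-catalysed exo-selective epoxy alcohol cyclisation used for oxepanes and polyether arrays, and it mirrors the presumed closure of the C3–O–C16 bridge that turns a cladiellin into a briarellin. Ring D closes in the 7-exo-tet mode (C4 stays outside the new ring), the alternative 8-endo attack at C4 being disfavoured by ring size and by the lower substitution of C4. C3 (S in 30) is controlled by inversion of the (3R)-epoxide carbon installed in step 14, C4 (R) is carried over unchanged from the epoxide, and no other stereocentre is touched. The step needs regioselectivity (C3 over C4), stereospecific anti opening and chemoselectivity over proton loss from the C3 methyl group or a 1,2-hydride shift; the cis relationship of the C1–C2 and C14–C15 bonds on ring A, fixed in step 11, should hold the CH(CH3)CH2OH arm over the face of C3 opposite to the epoxide oxygen, and low temperature with a non-nucleophilic acid and solvent should suppress the ionisation pathways. The ketone, the C6=C7 olefin and the bridging ether oxygen are poor nucleophiles toward the activated epoxide and cannot reach C3 through a favourable ring size.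

**Step 18**
Reactants: 30 oxepane alcohol; 31 butanoic anhydride
Product: 32 target CNP0271677.1
Conditions: (PrCO)2O (3 equiv), DMAP (0.2 equiv), Et3N, CH2Cl2, rt
Reagents that add atoms: butanoic anhydride (31), CCCC(=O)OC(=O)CCC
Why: DMAP-catalysed acylation of the only hydroxyl (secondary, at C4) with retention, since the C–O bond is not broken.

**Compound list**
1 | prop-2-yn-1-ol | C#CCO | starting material
2 | methylmagnesium bromide | C[Mg]Br | starting material
3 | allyl bromide | C=CCBr | starting material
4 | (2Z)-2-methylhexa-2,5-dien-1-ol | OC/C(C)=C\CC=C | intermediate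
5 | (2Z)-2-methylhexa-2,5-dienal | O=C/C(C)=C\CC=C | intermediate
6 | methyl propiolate | C#CC(=O)OC | starting material
7 | methyl (5Z)-4-hydroxy-5-methylnona-5,8-dien-2-ynoate (racemic) | COC(=O)C#CC(O)/C(C)=C\CC=C | intermediate
8 | methyl (5Z)-5-methyl-4-oxonona-5,8-dien-2-ynoate | COC(=O)C#CC(=O)/C(C)=C\CC=C | intermediate
9 | methyl (4R,5Z)-4-hydroxy-5-methylnona-5,8-dien-2-ynoate | COC(=O)C#C[C@H](O)/C(C)=C\CC=C | intermediate
10 | methyl (2Z,4S,5Z)-4-hydroxy-5-methylnona-2,5,8-trienoate | COC(=O)/C=C\[C@H](O)/C(C)=C\CC=C | intermediate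
11 | (5S)-5-[(2Z)-hexa-2,5-dien-2-yl]furan-2(5H)-one | O=C1C=C[C@H](O1)/C(C)=C\CC=C | intermediate
12 | (4R)-4-methyldihydrofuran-2(3H)-one | C[C@H]1COC(=O)C1 | starting material
13 | 1-propynyllithium | [Li]C#CC | starting material
14 | (6R)-7-hydroxy-6-methylhept-2-yn-4-one | C[C@H](CC(=O)C#CC)CO | intermediate
15 | tert-butyl(chloro)diphenylsilane | CC(C)(C)[Si](Cl)(c1ccccc1)c1ccccc1 | starting material
16 | (6R)-7-[tert-butyl(diphenyl)silyl]oxy-6-methylhept-2-yn-4-one | C[C@H](CC(=O)C#CC)CO[Si](c1ccccc1)(c1ccccc1)C(C)(C)C | intermediate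
17 | methanol | CO | starting material
18 | (2E,6R)-7-[tert-butyl(diphenyl)silyl]oxy-2-methoxy-6-methylhept-2-en-4-one | CO/C(C)=C/C(=O)C[C@@H](C)CO[Si](c1ccccc1)(c1ccccc1)C(C)(C)C | intermediate
19 | tert-butyl(chloro)dimethylsilane | CC(C)(C)[Si](C)(C)Cl | starting material
20 | tert-butyl{[(2R,3Z,5E)-4-[tert-butyl(dimethyl)silyl]oxy-6-methoxy-2-methylhepta-3,5-dien-1-yl]oxy}diphenylsilane | CO/C(C)=C/C(O[Si](C)(C)C(C)(C)C)=C/[C@@H](C)CO[Si](c1ccccc1)(c1ccccc1)C(C)(C)C | intermediate
21 | endo Diels–Alder adduct: cis-fused γ-lactone (C9=O) and cyclohexene silyl enol ether (C12=C13–OTBS), C11 with CH3 and OCH3, C2 with (2Z)-hexa-2,5-dien-2-yl, C14 with CH(CH3)CH2OTBDPS; C1, C2, C10, C14, C15 as in 32 | O=C1O[C@H](/C(C)=C\CC=C)[C@@H]2[C@H]1[C@](C)(OC)C=C(O[Si](C)(C)C(C)(C)C)[C@@H]2[C@@H](C)CO[Si](c1ccccc1)(c1ccccc1)C(C)(C)C | intermediate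
22 | lactol of 21 (C9–OH, both anomers) | OC1O[C@H](/C(C)=C\CC=C)[C@@H]2[C@H]1[C@](C)(OC)C=C(O[Si](C)(C)C(C)(C)C)[C@@H]2[C@@H](C)CO[Si](c1ccccc1)(c1ccccc1)C(C)(C)C | intermediate
23 | C9 methyl acetal (both anomers) of the bicyclic C11=C12–C13=O enone | COC1O[C@H](/C(C)=C\CC=C)[C@@H]2[C@H]1C(C)=CC(=O)[C@@H]2[C@@H](C)CO[Si](c1ccccc1)(c1ccccc1)C(C)(C)C | intermediate
24 | trimethyl(2-methylallyl)silane | C=C(C)C[Si](C)(C)C | starting material
25 | 2,5-cis-tetrahydrofuran enone with C9 methallyl, C2 (2Z)-hexa-2,5-dien-2-yl and C16 OTBDPS | C=C(C)C[C@@H]1O[C@H](/C(C)=C\CC=C)[C@@H]2[C@H]1C(C)=CC(=O)[C@@H]2[C@@H](C)CO[Si](c1ccccc1)(c1ccccc1)C(C)(C)C | intermediate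
26 | potassium peroxymonosulfate (active component of Oxone) | [K+].[O-]S(=O)(=O)OO | starting material
27 | (3R,4R)-3,4-epoxide of 25 | C=C(C)C[C@@H]1O[C@H]([C@]3(C)O[C@@H]3CC=C)[C@@H]2[C@H]1C(C)=CC(=O)[C@@H]2[C@@H](C)CO[Si](c1ccccc1)(c1ccccc1)C(C)(C)C | intermediate
28 | tricycle (rings A, B, C) with (6Z)-olefin, (3R,4R)-epoxide and C16 OTBDPS | O1[C@@H]2C/C=C(/C)C[C@@H]3O[C@H]([C@]12C)[C@@H]4[C@H]3C(C)=CC(=O)[C@@H]4[C@@H](C)CO[Si](c1ccccc1)(c1ccccc1)C(C)(C)C | intermediate
29 | tricyclic epoxy alcohol (C16–OH) | O1[C@@H]2C/C=C(/C)C[C@@H]3O[C@H]([C@]12C)[C@@H]4[C@H]3C(C)=CC(=O)[C@@H]4[C@@H](C)CO | intermediate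
30 | tetracyclic oxepane alcohol (C4–OH; 4-debutyryl target) | O[C@@H]1C/C=C(/C)C[C@@H]2O[C@H]3[C@@H]4[C@H]2C(C)=CC(=O)[C@@H]4[C@@H](C)CO[C@@]13C | intermediate
31 | butanoic anhydride | CCCC(=O)OC(=O)CCC | starting material
32 | CNP0271677.1 (C4 butanoate of 30) | CCCC(=O)O[C@@H]1C/C=C(/C)C[C@@H]2O[C@H]3[C@@H]4[C@H]2C(C)=CC(=O)[C@@H]4[C@@H](C)CO[C@@]13C | target

**Totals**
Total step count: 18. Longest linear sequence: 14 steps (steps 1–6, then 11–18); the diene branch (steps 7–10) joins at step 11.

**Steps most likely to fail**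

Step 11. The cycloaddition may be too slow: the diene carries a methyl group on the inside of one terminus and the butenolide is only a moderate dienophile, so thermal [1,5]-hydrogen shift or decomposition of the diene and erosion of endo selectivity can compete. Fallback, setting out from 16 and returning at 23: conjugate addition of dimethylamine (THF, rt) to the ynone would give the vinylogous amide (2E,6R)-7-[tert-butyl(diphenyl)silyl]oxy-2-(dimethylamino)-6-methylhept-2-en-4-one F1. Silylation with KN(SiMe3)2/TBSCl (THF, −78 °C) would give the much more electron-rich 1-amino-3-siloxy diene F2. Its cycloaddition with 11 (toluene, rt to 60 °C) should give the amino cycloadduct F3. Reduction with i-Bu2AlH (−78 °C) would pass through the amino lactol F4, and CSA (1.2 equiv) in MeOH would eliminate dimethylamine in place of methanol and rejoin the route at 23.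

Step 15. Ring closure to the nine-membered trisubstituted olefin may be outrun by oligomerisation through the terminal vinyl group or stall for conformational reasons. Fallback, setting out from 23 and returning at 28, with a Nozaki–Hiyama–Kishi closure in place of metathesis: allylation of 23 with (2-bromoallyl)trimethylsilane (TMSOTf, CH2Cl2, −78 °C) would give the C9 2-bromoallyl tetrahydrofuran F5. Shi epoxidation as in step 14 would give its (3R,4R)-epoxide F6. OsO4 (cat.)/NaIO4/2,6-lutidine (dioxane–H2O) would cleave only the electron-rich vinyl group to the C6 aldehyde F7. CrCl2/NiCl2 (cat.) in DMSO/THF at high dilution would close ring C to the C6 allylic alcohol with a C7 exo-methylene group F8. Reductive 1,3-transposition of this alcohol (o-nitrobenzenesulfonylhydrazide, PPh3, DEAD, N-methylmorpholine, THF, −30 °C → rt, through the allylic diazene) would move the double bond into the ring as the (6Z)-olefin and give 28.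

Step 17. The activated epoxide may ionise and then lose a proton from the C3 methyl group or undergo a 1,2-hydride shift instead of being captured by O16, if the hydroxyl cannot reach the rear face of C3 fast enough. Fallback, setting out from 28 and returning at 30, forming the other C–O bond of the bridge: HClO4 (cat.) in THF/H2O at 0 °C would open the epoxide with water at C3 with inversion and give the 3,4-diol silyl ether F9. Bu4NF/AcOH would give the triol F10. Tf2O/2,6-lutidine (CH2Cl2, −78 → 0 °C) would triflate the primary C16 hydroxyl selectively, and the tertiary C3 hydroxyl would displace the triflate to close the oxepane and give 30.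

**Further compounds**
F1 | step 11 | (2E,6R)-7-[tert-butyl(diphenyl)silyl]oxy-2-(dimethylamino)-6-methylhept-2-en-4-one | CN(C)/C(C)=C/C(=O)C[C@@H](C)CO[Si](c1ccccc1)(c1ccccc1)C(C)(C)C
F2 | step 11 | (2E,4Z,6R)-7-[tert-butyl(diphenyl)silyl]oxy-4-[tert-butyl(dimethyl)silyl]oxy-N,N,6-trimethylhepta-2,4-dien-2-amine | CN(C)/C(C)=C/C(O[Si](C)(C)C(C)(C)C)=C/[C@@H](C)CO[Si](c1ccccc1)(c1ccccc1)C(C)(C)C
F3 | step 11 | amino cycloadduct (as 21 with N(CH3)2 in place of OCH3 at C11) | O=C1O[C@H](/C(C)=C\CC=C)[C@@H]2[C@H]1[C@](C)(N(C)C)C=C(O[Si](C)(C)C(C)(C)C)[C@@H]2[C@@H](C)CO[Si](c1ccccc1)(c1ccccc1)C(C)(C)C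
F4 | step 11 | lactol of F3 (C9–OH, both anomers) | OC1O[C@H](/C(C)=C\CC=C)[C@@H]2[C@H]1[C@](C)(N(C)C)C=C(O[Si](C)(C)C(C)(C)C)[C@@H]2[C@@H](C)CO[Si](c1ccccc1)(c1ccccc1)C(C)(C)C
F5 | step 15 | C9 2-bromoallyl analogue of 25 | C=C(Br)C[C@@H]1O[C@H](/C(C)=C\CC=C)[C@@H]2[C@H]1C(C)=CC(=O)[C@@H]2[C@@H](C)CO[Si](c1ccccc1)(c1ccccc1)C(C)(C)C
F6 | step 15 | (3R,4R)-3,4-epoxide of F5 | C=C(Br)C[C@@H]1O[C@H]([C@]3(C)O[C@@H]3CC=C)[C@@H]2[C@H]1C(C)=CC(=O)[C@@H]2[C@@H](C)CO[Si](c1ccccc1)(c1ccccc1)C(C)(C)C
F7 | step 15 | C6 aldehyde from F6 | C=C(Br)C[C@@H]1O[C@H]([C@]3(C)O[C@@H]3CC=O)[C@@H]2[C@H]1C(C)=CC(=O)[C@@H]2[C@@H](C)CO[Si](c1ccccc1)(c1ccccc1)C(C)(C)C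
F8 | step 15 | tricyclic C6 allylic alcohol with C7 exo-methylene (C6 epimers), 3,4-epoxide and C16 OTBDPS | O1[C@@H]2CC(O)C(=C)C[C@@H]3O[C@H]([C@]12C)[C@@H]4[C@H]3C(C)=CC(=O)[C@@H]4[C@@H](C)CO[Si](c1ccccc1)(c1ccccc1)C(C)(C)C
F9 | step 17 | tricyclic 3,4-diol (C3–OH inverted relative to the epoxide, C4–OH retained), C16 OTBDPS | O[C@@H]1C/C=C(/C)C[C@@H]2O[C@H]([C@@]1(C)O)[C@@H]3[C@H]2C(C)=CC(=O)[C@@H]3[C@@H](C)CO[Si](c1ccccc1)(c1ccccc1)C(C)(C)C
F10 | step 17 | tricyclic 3,4,16-triol | O[C@@H]1C/C=C(/C)C[C@@H]2O[C@H]([C@@]1(C)O)[C@@H]3[C@H]2C(C)=CC(=O)[C@@H]3[C@@H](C)CO
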